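(The readings were computed for an exercise; scatter was added.)

11.2 min against 0.478 min: I read these two times from the earlier runs, a factor of 23.4 apart. Alder, cedar and birch vary the protic impurity charge at fixed starting complex, incoming ligand and time.

| setting | east | south | alder | cedar | birch |
|---|---|---|---|---|---|
| starting complex | 1.5 M | 1.5 M | 1.5 M | 1.5 M | 1.5 M |
| incoming ligand | 0.90 M | 0.90 M | 0.900 M | 0.900 M | 0.900 M |
| protic impurity | 0.085 M | 0.42 M | 0.0750 M | 0.150 M | 0.300 M |
| remark | run made earlier | run made earlier |  |  |  |
| time |  |  | 2.5 min | 2.5 min | 2.5 min |

| run | time / min | complex with one exchanged / % | starting complex / % | complex with two exchanged / % | over-reaction product / % |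
|---|---|---|---|---|---|
| east | 0.167 | 1.7 | 96.4 | 0 | 0 |
| east | 0.417 | 3.5 | 93.9 | 0 | 0 |
| east | 0.667 | 6.7 | 88.6 | 0 | 0.7 |
| east | 1.00 | 9.0 | 87.3 | 1.1 | 0.1 |
| east | 1.50 | 12.3 | 80.9 | 1.4 | 0 |
| east | 2.00 | 13.3 | 79.2 | 0.2 | 0.2 |
| east | 2.50 | 15.9 | 75.4 | 0 | 0.6 |
| south | 0.167 | 0.7 | 89.0 | 1.1 | 0.2 |
| south | 0.417 | 5.0 | 78.4 | 0.3 | 0 |
| south | 0.667 | 5.2 | 72.1 | 1.4 | 0 |
| south | 1.00 | 7.2 | 68.6 | 0 | 0.8 |
| south | 1.50 | 11.3 | 63.0 | 0.7 | 0.8 |
| south | 2.00 | 11.1 | 59.0 | 1.4 | 0.6 |
| south | 2.50 | 10.9 | 56.0 | 0.6 | 0.4 |

(each reading ± 1 percentage point)

- what may be going on: complex with two exchanged -> over-reaction product; protic impurity + starting complex -> quenched substrate; complex with one exchanged + incoming ligand <-> leaving ligand + complex with two exchanged; starting complex + incoming ligand <-> leaving ligand + complex with one exchanged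

* which of these there is most of at the end, counted by the starting complex in it, alder (complex with one exchanged / starting complex / over-reaction product / complex with two exchanged)
* which of these there is most of at the end, counted by the starting complex in it, cedar (complex with one exchanged / starting complex / over-reaction product / complex with two exchanged)
* which of these there is most of at the end, counted by the starting complex in it, birch (complex with one exchanged / starting complex / over-reaction product / complex with two exchanged)
* the largest of these amounts at the end, in percent of the starting complex charged, alder
* the largest of these amounts at the end, in percent of the starting complex charged, cedar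
* the largest of these amounts at the end, in percent of the starting complex charged, birch

On the proposed scheme, starting complex leaves by two ways: the quench, one impurity for one complex, and first exchange. In south, the listed forms at 0.417 min fell short of the charge by 16.3%, out of the 28.0% its impurity could take. That reading gave the quench time, over which unspent impurity shrinks by the factor e.

Because the quench ran far ahead of exchange, I took the two in turn. The impurity removes its fraction of the charge, then exchange shrinks the remainder pseudo-first-order, in proportion to what is left. Integrated, the fraction left is the part the impurity cannot reach times the exponential of minus time over the exchange time, the time in which exchange shrinks that part by the factor e. East's last reading gave that time. On south it predicts 57.5% against a reading of 56.0%, with a scatter of 1 percentage point.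

My figures were 75.9% for alder, 71.9% for cedar and 63.9% for birch. For birch I reckoned the loss to exchange at about 16.1%, less than my figure for the starting complex.

The forecast differed slightly from my figures. It named starting complex for alder, starting complex for cedar and starting complex for birch, at 76.5%, 72.5% and 63.5%, holding that “Each run therefore loses starting complex roughly equal to its impurity charge”.

Starting complex stayed ahead of complex with one exchanged in alder, cedar and birch, at 76.3%, 72.0% and 63.5%.

    complex with two exchanged → over-reaction product (k = 0.00790 s⁻¹)
    protic impurity + starting complex → quenched substrate (k = 0.0290 M⁻¹ s⁻¹)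
    complex with one exchanged + incoming ligand ⇌ leaving ligand + complex with two exchanged (K = 1.20, k = 0.00230 M⁻¹ s⁻¹)
    starting complex + incoming ligand ⇌ leaving ligand + complex with one exchanged (K = 3.50, k = 0.00200 M⁻¹ s⁻¹)

Birch left until 6.0 min had 0% of its impurity remaining, so I applied the same two factors with the same exchange time and got 46.7%. That flask held 52.3% of starting complex, 5.6 points above my figure, with incoming ligand down to 44% of its charge.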